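The numbers in the tables stem from a simulated flask with constants of no real substance, noise included.

If the loss of E is a one-way drain, a hot flask empties of E with one time constant, but if the drain also runs back, E stops at a fixed share of the converted L (thermodynamic control in place of kinetic control). The three flasks below differ in temperature, so I solve both versions.

| setting | Tuesday's | Sunday's | Saturday's | noon | spring | autumn |
|---|---|---|---|---|---|---|
| L | 1.4 mM | 2.2 mM | 1 mM | 1.0 mM | 1.0 mM | 1.0 mM |
| D | 2.5 equiv | 2.5 equiv | 2.5 equiv | 2.50 equiv | 2.50 equiv | 2.50 equiv |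
| J | 0.10 mM | 0.10 mM | 0.050 mM | 0.100 mM | 0.100 mM | 0.100 mM |
| temperature | 75 °C | 105 °C | 75 °C | 80 °C | 130 °C | 105 °C |
| remark | run made earlier | run made earlier | run made earlier |  |  |  |
| time |  |  |  | 5.0 min | 5.0 min | 5.0 min |

- Tuesday's (time / min: E / %, L / %): 0.500: 9.7, 72.2; 0.833: 18.1, 63.7; 1.50: 27.5, 53.0; 3.00: 31.9, 44.2; 6.00: 24.2, 38.5
- Sunday's (time / s: E / %, L / %): 10.0: 19.9, 43.2; 25.0: 16.1, 37.5; 50.0: 14.7, 33.0; 80.0: 10.3, 30.2; 120: 9.2, 27.0
- Saturday's (time / min: E / %, L / %): 0.500: 7.6, 77.1; 1.50: 24.7, 61.5; 3.00: 31.4, 48.1; 4.00: 28.7, 45.9; 6.00: 27.6, 41.6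

(each reading ± 1 percentage point)

- the numbers in the tables scatter by 1 percentage point (one standard deviation)

- which flask leads in amount of E, in percent of the L charged ("all alike" within 1.5 percentage points) (noon / spring / autumn / all alike)
- how much E is there at the end, in percent of the L charged: noon
- how much E is there at the end, in percent of the L charged: spring
- how much E is there at the end, in percent of the L charged: autumn

Sunday's run has autumn's temperature, so I read the one-way version off its E and let that drain run on to autumn's end with no feed: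

k = ln(14.7 % / 9.2 %) / (120 s − 50.0 s) = 0.402 min⁻¹

[E] at 5.0 min = 9.2 % · exp(−k · (5.0 min − 120 s)) = 2.76 %

For the other version I take Sunday's last reading, where E over the L that has gone gives 0.126, and this ratio, the resting share, is what I carry:

[E] at rest = s · (charged L − [L])

Autumn starts with less L than Sunday's run, and at the lower charge Saturday's L ends higher than Tuesday's by 3.1 percentage points, so I add that to Sunday's L and get 8.81 %.

The first figure allows no feed, and the second is an estimate, not a bound, made from one scattered share and a shift in L borrowed from the colder runs, with Sunday's E still falling when s was read. Sunday's fall runs at 0.711 min⁻¹ up to 80.0 s and then at 0.169 min⁻¹, slower, though scatter blurs this, and a one-way drain with no feed keeps its rate. So I commit to autumn near the second figure and put spring beside it. Saturday's share of 0.473 stands far above s, so the cold flask is still draining, and I expect noon below Saturday's 27.6 % but in the lead.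

The forecast, holding that “E is itself consumed”, gives 24 % for noon, 1 % for spring and 4 % for autumn, with noon leading. Its autumn stands lower than mine.

The steps in the flask are these:

    L + D ⇌ Q (K = 146 M⁻¹, k = 7.84 M⁻¹ s⁻¹, Ea = 68.0 kJ mol⁻¹, ΔH = 11.0 kJ mol⁻¹)
    Q ⇌ E + G (K = 0.00120 M, k = 0.0457 s⁻¹, Ea = 93.0 kJ mol⁻¹, ΔH = −39.0 kJ mol⁻¹)
    E ⇌ X (K = 6.03, k = 0.00460 s⁻¹, Ea = 103 kJ mol⁻¹, ΔH = −6.00 kJ mol⁻¹)
    D + J → Z (k = 110 M⁻¹ s⁻¹, Ea = 59.0 kJ mol⁻¹)
    (constants at 80 °C)

noon leads with 21.5 %, while spring gives 8.05 % and autumn 9.14 %. Autumn still holds 9.12 % at 50.0 min, and the half-life of E and X relaxing by that step alone, 0.208 min, is short against 5.0 min. With autumn's L of 32 %, the resting share gives 8.57 %. A neighbour of autumn with 6.20 equiv of D keeps 16 % of its L, so the share gives 10.6 %, and that flask holds 11.0 %.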